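**Plan**

1. Retrosynthetic cuts: first the three ether groups (ethyl and triisopropylsilyl on ring A, methyl on the ring C enol) and the aryl–acyl bond at C5 of ring A. Then two arene C–C bonds of ring A, C1–C6 and C2–C3 (C1 = the carbon bearing the side chain), which leaves 3-ethoxy-2-methylcyclobutenone and a siloxyalkyne that carries the stereocentre and ring C.
2. Enabling feature: ring A is a benzene ring with oxygen on C2, C4 and C6. The side-chain carbon C1 and the methyl carbon C3 each lie between two oxygen-bearing carbons, and C5 carries only the acyl group. An ynol ether supplies C1–C2 and a 3-alkoxy-2-methylcyclobutenone supplies C3–C6 (C6 as the new phenol carbon, C5 as CH).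
3. The siloxyalkyne goes back to a terminal alkyne, that to an aldehyde, and the bond from the stereocentre to ring C to syncarpic acid and (E)-5-methylhex-2-enal.
4. Forward: the C7 chain is joined to ring C by a Michael addition, its end is turned into an alkyne and then an ynol ether, ring A is built around the side chain by benzannulation, C5 is acylated and the ethers are cleaved.
5. Stereochemistry: the single stereocentre is set in the Michael addition by an (R)-diarylprolinol silyl ether (iminium catalysis) and carried through unchanged. Ring C stays an enol ether until the last step, so no retro-Michael path is open.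

Key step: step 7

Remark: a 2-substituted syncarpic acid has two enol oxygens that are exchanged by rotation about the bond to the side chain, so O-methylation gives a single enol ether. Syncarpic acid, the formyl ylide, 1-ethoxyprop-1-yne and both acid chlorides are taken as purchasable.

**Route**

Step 1
Reactants: 1 3-methylbutanal; 2 (triphenylphosphoranylidene)acetaldehyde
Product: 3 (2E)-5-methylhex-2-enal
Conditions: 1 (2 equiv), PhMe, 80 °C; distillation
Reagents that add atoms: none
Why: Wittig olefination with the formyl-stabilised ylide should give the (E)-enal, and the excess of the cheap aldehyde suppresses a second homologation of the less electrophilic product.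

Step 2
Reactants: 3 (2E)-5-methylhex-2-enal; 4 syncarpic acid (2,2,4,4-tetramethylcyclohexane-1,3,5-trione)
Product: 6 (4S)-2-hydroxy-6,6,8,8-tetramethyl-4-(2-methylpropyl)-3,4-dihydro-2H-chromene-5,7(6H,8H)-dione (both C2 anomers), via open-chain aldehyde 5 (not isolated)
Conditions: (R)-2-[diphenyl(trimethylsilyloxy)methyl]pyrrolidine (10 mol %), CH2Cl2, 0 °C to 20 °C
Reagents that add atoms: none
Why: Iminium-catalysed asymmetric Michael addition of a cyclic 1,3-diketone to an enal with a diarylprolinol silyl ether: the (E)-iminium ion of 3 is shielded on one face by the diphenyl(silyloxy)methyl group of the (R)-catalyst, so that the nucleophilic ring carbon of the syncarpic acid enol adds to the open face of the β-carbon and sets the (S)-centre, after which the aldehyde is trapped by the enol OH as the hemiacetal.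

Step 3
Reactants: 6 (4S)-2-hydroxy-6,6,8,8-tetramethyl-4-(2-methylpropyl)-3,4-dihydro-2H-chromene-5,7(6H,8H)-dione
Product: 7 (3S)-3-(2-methoxy-3,3,5,5-tetramethyl-4,6-dioxocyclohex-1-en-1-yl)-5-methylhexanal
Conditions: Me3SiCHN2 (1.3 equiv), PhMe–MeOH 4:1, 0 °C to 20 °C
Reagents that add atoms: trimethylsilyldiazomethane, C[Si](C)(C)C=[N+]=[N-]
Why: O-methylation of an acidic enol by diazomethane released from Me3SiCHN2 and methanol: lactol 6 is the ring–chain tautomer of the open-chain hydroxy-enone aldehyde from which it closed in step 2, this minor open form is a vinylogous carboxylic acid that protonates the diazoalkane and is methylated on oxygen, and its removal drains the equilibrium and leaves the aldehyde free.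

Step 4
Reactants: 7 (3S)-3-(2-methoxy-3,3,5,5-tetramethyl-4,6-dioxocyclohex-1-en-1-yl)-5-methylhexanal
Product: 9 3-methoxy-4,4,6,6-tetramethyl-2-[(3S)-5-methylhex-1-yn-3-yl]cyclohex-2-ene-1,5-dione, via alkenyl nonaflate 8 (not isolated)
Conditions: C4F9SO2F (1.2 equiv), t-BuN=P(pyrrolidin-1-yl)3 (2.5 equiv), DMF, −30 °C to 20 °C
Reagents that add atoms: none
Why: One-pot nonaflation–elimination of an enolisable aldehyde with a P1 phosphazene base: the aldehyde α-carbon is the only enolisable position (the ring C ketones have none), its enolate is sulfonylated on oxygen and a second equivalent of base eliminates nonaflate to the terminal alkyne, while the neighbouring stereocentre, whose C–H is not activated by a carbonyl group, should stay untouched by a base of this strength.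

Step 5
Reactants: 9 3-methoxy-4,4,6,6-tetramethyl-2-[(3S)-5-methylhex-1-yn-3-yl]cyclohex-2-ene-1,5-dione
Product: 12 3-methoxy-4,4,6,6-tetramethyl-2-[(3S)-5-methyl-1-(triisopropylsilyloxy)hex-1-yn-3-yl]cyclohex-2-ene-1,5-dione, via lithium acetylide 10 (not isolated), via lithium ynolate 11 (not isolated)
Conditions: t-BuOOH (1.1 equiv), LiN(SiMe3)2 (2.2 equiv), THF, −78 °C to 0 °C; then iPr3SiOTf (1.2 equiv), −78 °C to 0 °C
Reagents that add atoms: tert-butyl hydroperoxide, CC(C)(C)OO; triisopropylsilyl trifluoromethanesulfonate, CC(C)[Si](OS(=O)(=O)C(F)(F)F)(C(C)C)C(C)C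
Why: Oxidation of a lithium acetylide with lithium tert-butyl peroxide to the ynolate followed by O-silylation (the standard entry to triisopropylsilyloxyalkynes): ring C has no enolisable hydrogen and both its carbonyl groups are flanked by fully substituted carbons, so oxygen transfer to the acetylide should outrun carbonyl addition at low temperature, and the amide base is too weak to remove the propargylic hydrogen.

Step 6
Reactants: 13 1-ethoxyprop-1-yne; 14 acetyl chloride
Product: 16 3-ethoxy-2-methylcyclobut-2-en-1-one, via ketene 15 (not isolated)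
Conditions: Et3N, Et2O, 0 °C to 20 °C, slow addition of 14
Reagents that add atoms: none
Why: [2+2] cycloaddition of ketene, formed by dehydrochlorination of acetyl chloride, with an alkoxyalkyne: the methyl-bearing alkyne carbon is the nucleophilic one and bonds to the ketene carbonyl carbon, which gives the 3-ethoxy-2-methyl isomer.

Step 7
Reactants: 12 3-methoxy-4,4,6,6-tetramethyl-2-[(3S)-5-methyl-1-(triisopropylsilyloxy)hex-1-yn-3-yl]cyclohex-2-ene-1,5-dione; 16 3-ethoxy-2-methylcyclobut-2-en-1-one
Product: 21 2-[(1S)-1-[4-ethoxy-6-hydroxy-3-methyl-2-(triisopropylsilyloxy)phenyl]-3-methylbutyl]-3-methoxy-4,4,6,6-tetramethylcyclohex-2-ene-1,5-dione, via vinylketene 17 (not isolated), via vinylcyclobutenone 18 (not isolated), via dienylketene 19 (not isolated), via cyclohexadienone 20 (not isolated)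
Conditions: 16 (1.5 equiv), PhMe, 80 °C then 110 °C, sealed tube
Reagents that add atoms: none
Why: Heat opens 16 by a 4π electrocyclic reaction to vinylketene 17, whose ketene C=C adds to the electron-rich triple bond of 12 in a [2+2] cycloaddition; the resulting 4-vinylcyclobutenone 18 opens again (4π) to dienylketene 19, which closes by a thermal disrotatory 6π electrocyclisation, the one ring-forming event that makes the six-membered carbocycle ring A, and cyclohexadienone 20 tautomerises to phenol 21. The closest known reaction is the Danheiser benzannulation of cyclobutenones with trialkylsilyloxyalkynes to resorcinol monosilyl ethers, here run with a 3-alkoxycyclobutenone so that the third oxygen is already in place. No stereocentre is formed (the quaternary carbon of 18 disappears on ring opening) and the existing one is a spectator, because the cascade is driven by release of strain in two four-membered rings and by aromatisation and needs neither acid nor base. The selectivity needed is the orientation of the ketene–alkyne cycloaddition, and the polarisation of the ynol ether secures it: the alkyne carbon remote from oxygen, which bears the stereocentre, is the nucleophilic one and bonds to the ketene carbonyl carbon, so that the side chain ends up between the new OH and the silyloxy group and the methyl group between the silyloxy and ethoxy groups. The triisopropylsilyl group cannot leave by a retro-ene path as an ethyl group could and slows the silyl shift to a silylketene, and the excess of 16 makes up for vinylketene lost to oligomerisation.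

Step 8
Reactants: 21 2-[(1S)-1-[4-ethoxy-6-hydroxy-3-methyl-2-(triisopropylsilyloxy)phenyl]-3-methylbutyl]-3-methoxy-4,4,6,6-tetramethylcyclohex-2-ene-1,5-dione; 22 3-phenylpropanoyl chloride
Product: 23 2-[(1S)-1-[4-ethoxy-6-hydroxy-3-methyl-5-(3-phenylpropanoyl)-2-(triisopropylsilyloxy)phenyl]-3-methylbutyl]-3-methoxy-4,4,6,6-tetramethylcyclohex-2-ene-1,5-dione
Conditions: TiCl4 (2.2 equiv), CH2Cl2, −78 °C to −20 °C
Reagents that add atoms: none
Why: Friedel–Crafts acylation directed by the aryloxytitanium trichloride formed from the phenol and TiCl4: C5 is the only unsubstituted ring position, lies ortho to the phenol oxygen and to OEt and para to the silyloxy group, and should be acylated at low temperature, where the silyl ether, the enol ether and the benzylic stereocentre are left alone.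

Step 9
Reactants: 23 2-[(1S)-1-[4-ethoxy-6-hydroxy-3-methyl-5-(3-phenylpropanoyl)-2-(triisopropylsilyloxy)phenyl]-3-methylbutyl]-3-methoxy-4,4,6,6-tetramethylcyclohex-2-ene-1,5-dione
Product: 24 2-[(1S)-1-[4-ethoxy-2,6-dihydroxy-3-methyl-5-(3-phenylpropanoyl)phenyl]-3-methylbutyl]-3-methoxy-4,4,6,6-tetramethylcyclohex-2-ene-1,5-dione
Conditions: Bu4NF (1.1 equiv), AcOH (1.1 equiv), THF, 0 °C
Reagents that add atoms: none
Why: Fluoride-mediated cleavage of an aryl silyl ether; with ring C still an enol ether there is no stabilised leaving group for a retro-Michael fragmentation at the benzylic carbon, so the buffered fluoride should not racemise it.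

Step 10
Reactants: 24 2-[(1S)-1-[4-ethoxy-2,6-dihydroxy-3-methyl-5-(3-phenylpropanoyl)phenyl]-3-methylbutyl]-3-methoxy-4,4,6,6-tetramethylcyclohex-2-ene-1,5-dione
Product: 25 3-hydroxy-4,4,6,6-tetramethyl-2-[(1S)-3-methyl-1-[2,4,6-trihydroxy-3-methyl-5-(3-phenylpropanoyl)phenyl]butyl]cyclohex-2-ene-1,5-dione (CNP0188786.1)
Conditions: BBr3 (5 equiv), CH2Cl2, −78 °C to 0 °C; then H2O, 0 °C
Reagents that add atoms: none
Why: Lewis-acid ether cleavage with BBr3: the ethyl ether ortho to the ketone is cleaved with chelation assistance and the vinylogous methyl ester of ring C by bromide attack on its methyl group, and the low temperature and short contact time should keep acid-promoted cyclodehydration to a xanthene and ionisation at the benzylic carbon from setting in.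

**Compound list**

1 | 3-methylbutanal | CC(C)CC=O | starting material
2 | (triphenylphosphoranylidene)acetaldehyde | O=CC=P(c1ccccc1)(c1ccccc1)c1ccccc1 | starting material
3 | (2E)-5-methylhex-2-enal | CC(C)C/C=C/C=O | intermediate
4 | syncarpic acid (2,2,4,4-tetramethylcyclohexane-1,3,5-trione) | CC1(C)C(=O)CC(=O)C(C)(C)C1=O | starting material
5 | (3S)-3-(2-hydroxy-3,3,5,5-tetramethyl-4,6-dioxocyclohex-1-en-1-yl)-5-methylhexanal (open-chain Michael adduct, not isolated) | O=CC[C@H](CC(C)C)C1=C(O)C(C)(C)C(=O)C(C)(C)C1=O | intermediate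
6 | (4S)-2-hydroxy-6,6,8,8-tetramethyl-4-(2-methylpropyl)-3,4-dihydro-2H-chromene-5,7(6H,8H)-dione (both C2 anomers) | OC1C[C@H](CC(C)C)C2=C(O1)C(C)(C)C(=O)C(C)(C)C2=O | intermediate
7 | (3S)-3-(2-methoxy-3,3,5,5-tetramethyl-4,6-dioxocyclohex-1-en-1-yl)-5-methylhexanal | O=CC[C@H](CC(C)C)C1=C(OC)C(C)(C)C(=O)C(C)(C)C1=O | intermediate
8 | (3S)-3-(2-methoxy-3,3,5,5-tetramethyl-4,6-dioxocyclohex-1-en-1-yl)-5-methylhex-1-en-1-yl nonafluorobutane-1-sulfonate (E/Z mixture, not isolated) | O=S(=O)(OC=C[C@H](CC(C)C)C1=C(OC)C(C)(C)C(=O)C(C)(C)C1=O)C(F)(F)C(F)(F)C(F)(F)C(F)(F)F | intermediate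
9 | 3-methoxy-4,4,6,6-tetramethyl-2-[(3S)-5-methylhex-1-yn-3-yl]cyclohex-2-ene-1,5-dione | C#C[C@H](CC(C)C)C1=C(OC)C(C)(C)C(=O)C(C)(C)C1=O | intermediate
10 | [(3S)-3-(2-methoxy-3,3,5,5-tetramethyl-4,6-dioxocyclohex-1-en-1-yl)-5-methylhex-1-yn-1-yl]lithium (not isolated) | [Li]C#C[C@H](CC(C)C)C1=C(OC)C(C)(C)C(=O)C(C)(C)C1=O | intermediate
11 | lithium (3S)-3-(2-methoxy-3,3,5,5-tetramethyl-4,6-dioxocyclohex-1-en-1-yl)-5-methylhex-1-yn-1-olate (not isolated) | [Li]OC#C[C@H](CC(C)C)C1=C(OC)C(C)(C)C(=O)C(C)(C)C1=O | intermediate
12 | 3-methoxy-4,4,6,6-tetramethyl-2-[(3S)-5-methyl-1-(triisopropylsilyloxy)hex-1-yn-3-yl]cyclohex-2-ene-1,5-dione | CC(C)[Si](C(C)C)(C(C)C)OC#C[C@H](CC(C)C)C1=C(OC)C(C)(C)C(=O)C(C)(C)C1=O | intermediate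
13 | 1-ethoxyprop-1-yne | CCOC#CC | starting material
14 | acetyl chloride | CC(=O)Cl | starting material
15 | ketene (ethenone, not isolated) | C=C=O | intermediate
16 | 3-ethoxy-2-methylcyclobut-2-en-1-one | CCOC1=C(C)C(=O)C1 | intermediate
17 | 3-ethoxy-2-methylbuta-1,3-dien-1-one (vinylketene, not isolated) | C=C(OCC)C(C)=C=O | intermediate
18 | 4-(1-ethoxyethenyl)-4-methyl-3-(triisopropylsilyloxy)cyclobut-2-en-1-one carrying at C2 the 1-(2-methoxy-3,3,5,5-tetramethyl-4,6-dioxocyclohex-1-en-1-yl)-3-methylbutyl group with the arrangement in space of 12; ring C4 as a mixture (not isolated) | O=C1C([C@H](CC(C)C)C2=C(OC)C(C)(C)C(=O)C(C)(C)C2=O)=C(O[Si](C(C)C)(C(C)C)C(C)C)C1(C)C(OCC)=C | intermediate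
19 | 5-ethoxy-4-methyl-3-(triisopropylsilyloxy)hexa-1,3,5-trien-1-one carrying at C2 the same side chain, ketene and ethoxyvinyl groups cis on the C3=C4 bond (not isolated) | O=C=C([C@H](CC(C)C)C1=C(OC)C(C)(C)C(=O)C(C)(C)C1=O)/C(O[Si](C(C)C)(C(C)C)C(C)C)=C(C)\C(OCC)=C | intermediate
20 | 5-ethoxy-4-methyl-3-(triisopropylsilyloxy)cyclohexa-2,4-dien-1-one carrying at C2 the same side chain (not isolated) | O=C1CC(OCC)=C(C)C(O[Si](C(C)C)(C(C)C)C(C)C)=C1[C@H](CC(C)C)C2=C(OC)C(C)(C)C(=O)C(C)(C)C2=O | intermediate
21 | 2-[(1S)-1-[4-ethoxy-6-hydroxy-3-methyl-2-(triisopropylsilyloxy)phenyl]-3-methylbutyl]-3-methoxy-4,4,6,6-tetramethylcyclohex-2-ene-1,5-dione | CCOc1c(C)c(O[Si](C(C)C)(C(C)C)C(C)C)c([C@H](CC(C)C)C2=C(OC)C(C)(C)C(=O)C(C)(C)C2=O)c(O)c1 | intermediate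
22 | 3-phenylpropanoyl chloride | O=C(Cl)CCc1ccccc1 | starting material
23 | 2-[(1S)-1-[4-ethoxy-6-hydroxy-3-methyl-5-(3-phenylpropanoyl)-2-(triisopropylsilyloxy)phenyl]-3-methylbutyl]-3-methoxy-4,4,6,6-tetramethylcyclohex-2-ene-1,5-dione | CCOc1c(C)c(O[Si](C(C)C)(C(C)C)C(C)C)c([C@H](CC(C)C)C2=C(OC)C(C)(C)C(=O)C(C)(C)C2=O)c(O)c1C(=O)CCc3ccccc3 | intermediate
24 | 2-[(1S)-1-[4-ethoxy-2,6-dihydroxy-3-methyl-5-(3-phenylpropanoyl)phenyl]-3-methylbutyl]-3-methoxy-4,4,6,6-tetramethylcyclohex-2-ene-1,5-dione | CCOc1c(C)c(O)c([C@H](CC(C)C)C2=C(OC)C(C)(C)C(=O)C(C)(C)C2=O)c(O)c1C(=O)CCc3ccccc3 | intermediate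
25 | 3-hydroxy-4,4,6,6-tetramethyl-2-[(1S)-3-methyl-1-[2,4,6-trihydroxy-3-methyl-5-(3-phenylpropanoyl)phenyl]butyl]cyclohex-2-ene-1,5-dione (CNP0188786.1) | Cc1c(O)c(C(=O)CCc2ccccc2)c(O)c([C@H](CC(C)C)C2=C(O)C(C)(C)C(=O)C(C)(C)C2=O)c1O | target

**Step count and risks**

Total: 10 steps. Longest linear sequence: 9 steps (steps 1–5 and 7–10); step 6 is a one-step side branch.

Steps most likely to fail:

1. Step 7 (benzannulation). The vinylogous-ester stabilisation of 16 raises the barrier of its ring opening, so 17 may form only at temperatures at which 12 rearranges to a silylketene, and the hindered alkyne may react more slowly than 17 oligomerises. The fallback sets out from 12 and returns at 21; it generates the same vinylketene 17 at 20 °C by photochemical Wolff rearrangement of a diazo ketone. Stille acylation of propanoyl chloride with tributyl(1-ethoxyethenyl)stannane (PdCl2(PPh3)2, PhMe, 80 °C) gives 2-ethoxypent-1-en-3-one F1. Trifluoroacetylation of its only enolisable position (LiN(SiMe3)2, CF3CO2CH2CF3, THF, −78 °C) gives 2-ethoxy-6,6,6-trifluoro-4-methylhex-1-ene-3,5-dione F2, which is treated without isolation with MsN3 and Et3N to give 2-diazo-4-ethoxypent-4-en-3-one F3 by detrifluoroacetylative diazo transfer. Irradiation of F3 (300 nm) with 12 in CH2Cl2 at 20 °C, where the 1-ethoxyvinyl group migrates, and then warming to 80 °C should lead through 17, 18, 19 and 20 to 21.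

2. Step 5 (ynol ether formation). Addition of acetylide 10 to a ring C carbonyl group, or attack of the peroxide on the enone, may compete with oxygen transfer. The fallback sets out from 9 and returns at 12 through ynolate 11; it reverses the polarity of the alkyne carbon. Alkyne 9 and PhI(OH)OTs (CH2Cl2, 20 °C) give the alkynyl(phenyl)iodonium tosylate F4. Catalytic CuOTf in MeCN converts it with loss of iodobenzene into the alkynyl tosylate F5. MeLi (THF, −78 °C) cleaves the S–O bond of F5 within minutes to give 11, which is silylated with iPr3SiOTf as in step 5.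

3. Step 4 (aldehyde to alkyne). Aldol self-condensation of 7 under the base, or slow syn elimination from the (E)-isomer of 8, may hold the yield down, and any stronger base used to force the elimination risks propargyl–allenyl isomerisation that erodes the configuration. The fallback sets out from 4 and returns at 9; it forms the bond from ring C to the propargylic carbon by copper-catalysed asymmetric propargylic alkylation. Purchased 5-methylhex-1-yn-3-ol is acetylated (Ac2O, Et3N, DMAP) to racemic 5-methylhex-1-yn-3-yl acetate F6. With 4, CuOTf·1/2C6H6 and a chiral pybox ligand (iPr2NEt, MeOH, −20 °C), F6 should give 3-hydroxy-4,4,6,6-tetramethyl-2-[(3S)-5-methylhex-1-yn-3-yl]cyclohex-2-ene-1,5-dione F7 through the allenylidene complex of the CuOTf–pybox catalyst, attacked at its γ-carbon. The ligand enantiomer is chosen for the (S)-product, and the reaction is stopped before the enol adds to the alkyne. Methylation of F7 with Me3SiCHN2 as in step 3 gives 9.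

Further compounds
F1 | step 7 | 2-ethoxypent-1-en-3-one | C=C(OCC)C(=O)CC
F2 | step 7 | 2-ethoxy-6,6,6-trifluoro-4-methylhex-1-ene-3,5-dione | C=C(OCC)C(=O)C(C)C(=O)C(F)(F)F
F3 | step 7 | 2-diazo-4-ethoxypent-4-en-3-one | C=C(OCC)C(=O)C(C)=[N+]=[N-]
F4 | step 5 | [(3R)-3-(2-methoxy-3,3,5,5-tetramethyl-4,6-dioxocyclohex-1-en-1-yl)-5-methylhex-1-yn-1-yl](phenyl)iodonium 4-methylbenzenesulfonate (same arrangement in space as in 9; iodine changes the descriptor) | c1ccccc1[I+]C#C[C@H](CC(C)C)C2=C(OC)C(C)(C)C(=O)C(C)(C)C2=O.Cc3ccc(cc3)S(=O)(=O)[O-]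
F5 | step 5 | (3S)-3-(2-methoxy-3,3,5,5-tetramethyl-4,6-dioxocyclohex-1-en-1-yl)-5-methylhex-1-yn-1-yl 4-methylbenzenesulfonate | Cc1ccc(cc1)S(=O)(=O)OC#C[C@H](CC(C)C)C2=C(OC)C(C)(C)C(=O)C(C)(C)C2=O
F6 | step 4 | 5-methylhex-1-yn-3-yl acetate (racemic) | CC(=O)OC(CC(C)C)C#C
F7 | step 4 | 3-hydroxy-4,4,6,6-tetramethyl-2-[(3S)-5-methylhex-1-yn-3-yl]cyclohex-2-ene-1,5-dione | C#C[C@H](CC(C)C)C1=C(O)C(C)(C)C(=O)C(C)(C)C1=O
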